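Remark on the chemistry: the rings are lettered A to F from left to right in the SMILES. In every ring C1 is the carbon bonded to the ether oxygen that points to the preceding ring (in ring A, to ring B). The target has no stereocentre, so no configuration has to be set.

## Analysis of the target

The target (C36H26O21) is a linear hexamer of six benzene rings held together only by five diaryl ether bonds; it has sixteen free phenolic hydroxyls and no stereocentre. Rings A, B, D and F are 1,2,3,5-tetraoxygenated; rings C and E are pentaoxygenated and carry two aryloxy groups on neighbouring carbons. Three ether bonds are of a "para type": C1(A)–O–C1(B), C4(B)–O–C1(C) and C4(D)–O–C1(E), each from a carbon flanked by two hydroxyls to an unhindered C1. Two are of an "ortho type": C2(C)–O–C1(D) and C2(E)–O–C1(F), where C2 sits between the C1 aryloxy carbon and the C3 hydroxyl carbon of a pentaoxygenated ring. These two C2–O bonds are the hard part, because the carbon is doubly ortho-substituted and on an extremely electron-rich ring, the worst case for copper-mediated or SNAr ether formation. The feature that the route exploits is that C2 of rings C and E lies next to the contiguous triol C3–OH/C4–OH/C5–OH. The C4/C5 catechol pair can be raised to an o-quinone, which makes the ring CH carbons electrophilic. The free polyphenol (pyrogallol and hydroxyhydroquinone units) is very sensitive to air and base, so free hydroxyls should appear only in the last step. The remaining difficulty is bookkeeping: sixteen oxygens must be told apart with as few protecting-group operations as possible.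

## Retrosynthetic reasoning

Target 27 is traced back to 26 by one global hydrogenolysis. In 26 every hydroxyl except the C4/C5 catechol of ring C is a benzyl ether (one 4-methoxybenzyl ether on ring A), so that the sensitive polyphenol is released under neutral, reductive conditions.

The C2(C)–O bond of 26 is cut. This is the central ortho-type bond; cutting it splits the hexamer into two halves of equal size, the trimer catechol 24 (rings A–B–C) and the trimer phenol 18 (rings D–E–F). In the forward direction ring C of 24, the only ring with free hydroxyls, is oxidised to the o-quinone 25, and the phenol oxygen of 18 adds to a ring CH carbon of 25. No halogen has to be placed on the pentaoxygenated ring, and no coupling at a doubly ortho-substituted carbon by a metal is needed. Ring C of 24 is symmetric apart from its protecting group, so attack at either CH carbon leads to the same target.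

Phenol 18 is traced through 17 and 16 to the dimer catechol 11 and phenol 14 by the same cut at C2(E)–O. Benzylation of the new catechol (16 to 17) and acidolysis of the 4-methoxybenzyl ether (17 to 18) free the C1(D) oxygen as the only nucleophile of the D–E–F half.

Catechols 24 and 11 are traced to the aldehydes 21 and 8 through 22 and 9. A formyl group flanked by two benzyloxy groups stands for the C4 hydroxyl, and one flanking benzyl ether is removed by chelation. Oxidation of the resulting salicylaldehyde then gives the catechol without any extra protecting group.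

The para-type bonds C4(B)–O–C1(C) in 21 and C1(A)–O–C1(B) (equally C4(D)–O–C1(E)) in 8 are cut at the unhindered C1 of the ring that carries the formyl group. This gives the hindered phenols 20 and 5 and the single bromo aldehyde 7. The formyl group of 7 activates the bromide, and after the coupling it is converted into the next phenol (8 to 20) or into the catechol, so one building block serves for rings B, C and E. Dimer 8 is common to both halves of the molecule.

Phenol 5 comes from 1 through 2 and 3, bromo aldehyde 7 from 6, and phenol 14 from 12, in each case by standard etherification and formyl-to-hydroxyl oxidation.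

## Alternatives that were turned down

Alternative 1: the textbook route. All five C–O bonds are cut as aryl bromide plus phenol and made by iterative copper-mediated Ullmann couplings of O-methylated building blocks in a linear A-to-F sequence. It ends in the hexadecamethyl ether A1 and a sixteen-fold Lewis-acid ether cleavage. It was turned down for three reasons. The two ortho-type bonds must be made at bromides flanked by two oxygenated carbons on pentaoxygenated rings, where the coupling is disfavoured both sterically and electronically. Each pentaoxygenated ring needs its own building block with a bromine and several differentiated oxygens, at a cost of several steps per block in a strictly linear sequence of more than twenty steps. The last step would be a harsh sixteen-fold demethylation that releases an air-sensitive polyphenol in the presence of boron salts.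

Alternative 2: rings C and E as doubly electrophilic linchpins. Both C–O bonds of ring C (C1–O and C2–O) are cut at once, back to the dibromo-o-quinone A2. The forward key step is a sequential addition–elimination (vinylogous acyl substitution) of two different phenoxides such as those of 20 and 18 on A2, followed by reduction. It was turned down because the two bromine-bearing carbons of A2 differ only through the remote benzyloxy group, so nothing in the substrate decides which phenoxide enters where, and the wrong order gives a constitutional isomer that does not converge on the target. In addition, an aryloxy group once installed is itself a vinylogous ester leaving group, so the second phenoxide can displace the first. Four of the five ether bonds would rest on this uncontrolled selectivity.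

Alternative 3: building the phloroglucinol-type rings from chains. Rings A, B and D are 2-aryloxyphloroglucinols, so their ring C–C bonds can be cut. The phenol of the preceding fragment is O-alkylated and the triketo ester A3 is folded by Claisen condensation into the trihydroxyphenyl ether A4. It was turned down because it forms only the para-type bonds, which are the easy ones, and leaves the ortho-type bonds at C2 of rings C and E untouched. Each cyclisation also delivers three free hydroxyls, of which the one para to the ether must be told from the two ortho ones before the chain can grow. Three such sequences in series, each with a retro-Claisen-prone 3,5-diketo ester, cost more steps than they save.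

Key step: step 16

## Route

Step 1
Reactants: 1 2,4,6-trihydroxybenzaldehyde
Product: 2 2,6-dihydroxy-4-[(4-methoxybenzyl)oxy]benzaldehyde
Conditions: 4-methoxybenzyl chloride, KHCO3, DMF, 40 °C
Reagents that add atoms: 4-methoxybenzyl chloride, COc1ccc(CCl)cc1
Why: Williamson etherification; the 4-hydroxyl is the most acidic and the only one not hydrogen-bonded to the formyl group, so a weak base should alkylate it selectively.

Step 2
Reactants: 2 2,6-dihydroxy-4-[(4-methoxybenzyl)oxy]benzaldehyde
Product: 3 2,6-bis(benzyloxy)-4-[(4-methoxybenzyl)oxy]benzaldehyde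
Conditions: BnBr, K2CO3, DMF, 70 °C
Reagents that add atoms: benzyl bromide, BrCc1ccccc1
Why: Williamson benzylation of the two chelated ortho hydroxyls under forcing conditions; the formyl group deactivates the ring against C-alkylation.

Step 3
Reactants: 3 2,6-bis(benzyloxy)-4-[(4-methoxybenzyl)oxy]benzaldehyde
Product: 5 2,6-bis(benzyloxy)-4-[(4-methoxybenzyl)oxy]phenol, via aryl formate 4 (not isolated)
Conditions: mCPBA, CH2Cl2, 0 °C; NaHCO3 wash; K2CO3 (cat.), MeOH, rt, Ar
Reagents that add atoms: mCPBA, O=C(OO)c1cccc(Cl)c1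
Why: Baeyer–Villiger (Dakin-type) oxidation; the 2,4,6-trialkoxyaryl group migrates readily and the formate is removed by methanolysis.

Step 4
Reactants: 6 4-bromo-2,6-difluorobenzaldehyde
Product: 7 2,6-bis(benzyloxy)-4-bromobenzaldehyde
Conditions: BnOH, Cs2CO3, DMF, 60 °C
Reagents that add atoms: benzyl alcohol, OCc1ccccc1
Why: double SNAr at the two fluorides ortho to the formyl group; bromide is a far poorer leaving group in SNAr and should stay in place.

Step 5
Reactants: 5 2,6-bis(benzyloxy)-4-[(4-methoxybenzyl)oxy]phenol; 7 2,6-bis(benzyloxy)-4-bromobenzaldehyde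
Product: 8 2,6-bis(benzyloxy)-4-{2,6-bis(benzyloxy)-4-[(4-methoxybenzyl)oxy]phenoxy}benzaldehyde
Conditions: CuI (10 mol %), picolinic acid (20 mol %), K3PO4, DMSO, 90 °C, Ar
Reagents that add atoms: none
Why: Ullmann-type copper-catalysed C–O coupling; the ligand system tolerates doubly ortho-substituted phenols, and the bromide is unhindered and activated by the para formyl group, which is not enolisable.

Step 6
Reactants: 8 2,6-bis(benzyloxy)-4-{2,6-bis(benzyloxy)-4-[(4-methoxybenzyl)oxy]phenoxy}benzaldehyde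
Product: 9 2-(benzyloxy)-4-{2,6-bis(benzyloxy)-4-[(4-methoxybenzyl)oxy]phenoxy}-6-hydroxybenzaldehyde
Conditions: MgBr2·OEt2, toluene–Et2O, 60 °C; aq. NH4Cl
Reagents that add atoms: none
Why: chelation-controlled debenzylation; magnesium bridges the carbonyl oxygen and one ortho benzyloxy oxygen and bromide attacks that benzyl group. The magnesium phenoxide chelate formed should protect the second ortho ether, and no other ether has a carbonyl neighbour.

Step 7
Reactants: 9 2-(benzyloxy)-4-{2,6-bis(benzyloxy)-4-[(4-methoxybenzyl)oxy]phenoxy}-6-hydroxybenzaldehyde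
Product: 11 3-(benzyloxy)-5-{2,6-bis(benzyloxy)-4-[(4-methoxybenzyl)oxy]phenoxy}benzene-1,2-diol, via catechol monoformate 10 (not isolated)
Conditions: mCPBA, CH2Cl2, 0 °C; NaHCO3 wash; degassed MeOH, KHCO3 (cat.), 0 °C, Ar
Reagents that add atoms: mCPBA, O=C(OO)c1cccc(Cl)c1
Why: Dakin oxidation of a salicylaldehyde to a catechol, run with a peracid and a weakly basic methanolysis so that the electron-rich catechol never meets alkaline peroxide or air.

Step 8
Reactants: 12 3,4,5-tris(benzyloxy)benzaldehyde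
Product: 14 3,4,5-tris(benzyloxy)phenol, via aryl formate 13 (not isolated)
Conditions: mCPBA, CH2Cl2, rt; NaHCO3 wash; K2CO3 (cat.), MeOH, rt
Reagents that add atoms: mCPBA, O=C(OO)c1cccc(Cl)c1
Why: Baeyer–Villiger oxidation of a 3,4,5-trialkoxybenzaldehyde, in which the para alkoxy group favours aryl migration, followed by methanolysis of the formate.

Step 9
Reactants: 11 3-(benzyloxy)-5-{2,6-bis(benzyloxy)-4-[(4-methoxybenzyl)oxy]phenoxy}benzene-1,2-diol; 14 3,4,5-tris(benzyloxy)phenol
Product: 16 3-(benzyloxy)-5-{2,6-bis(benzyloxy)-4-[(4-methoxybenzyl)oxy]phenoxy}-4-[3,4,5-tris(benzyloxy)phenoxy]benzene-1,2-diol, via o-quinone 15 (not isolated)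
Conditions: Ag2O, 4 Å molecular sieves, CH2Cl2, −20 °C, filtered under Ar; filtrate added to 14, Cs2CO3 (20 mol %), DMF, −40 to 0 °C; aq. Na2S2O4 work-up
Reagents that add atoms: none
Why: Proposed new method: dehydrogenation of the only free catechol gives o-quinone 15, the phenoxide of 14 adds through oxygen to a ring CH carbon (C2, beta to the C4 carbonyl, or C6, delta to it), and tautomerisation to the aromatic catechol makes the addition irreversible; the closest known reaction type is the oxa-Michael addition of phenols to catechol-derived o-quinones (aryloxycatechols from copper–amine phenol oxidations, C–O linked digallates from gallate o-quinones), new here for a quinone that carries only donor substituents. This step tests the key reaction on the small dimer with a cheap nucleophile.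

Step 10
Reactants: 16 3-(benzyloxy)-5-{2,6-bis(benzyloxy)-4-[(4-methoxybenzyl)oxy]phenoxy}-4-[3,4,5-tris(benzyloxy)phenoxy]benzene-1,2-diol
Product: 17 1,2,3-tris(benzyloxy)-5-{2,6-bis(benzyloxy)-4-[(4-methoxybenzyl)oxy]phenoxy}-4-[3,4,5-tris(benzyloxy)phenoxy]benzene
Conditions: BnBr, K2CO3, DMF, rt, Ar
Reagents that add atoms: benzyl bromide, BrCc1ccccc1
Why: Williamson benzylation of the catechol; ring E then carries three equal benzyloxy groups, so addition at C2 or at C6 in step 9 leads to the same compound 17.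

Step 11
Reactants: 17 1,2,3-tris(benzyloxy)-5-{2,6-bis(benzyloxy)-4-[(4-methoxybenzyl)oxy]phenoxy}-4-[3,4,5-tris(benzyloxy)phenoxy]benzene
Product: 18 3,5-bis(benzyloxy)-4-{3,4,5-tris(benzyloxy)-2-[3,4,5-tris(benzyloxy)phenoxy]phenoxy}phenol
Conditions: TFA (5 vol %), 1,3-dimethoxybenzene, CH2Cl2, 0 °C
Reagents that add atoms: none
Why: acidolysis of the aryl 4-methoxybenzyl ether; the stabilised benzylic cation is trapped by 1,3-dimethoxybenzene, while plain benzyl aryl ethers should be stable to dilute acid at 0 °C.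

Step 12
Reactants: 8 2,6-bis(benzyloxy)-4-{2,6-bis(benzyloxy)-4-[(4-methoxybenzyl)oxy]phenoxy}benzaldehyde
Product: 20 2,6-bis(benzyloxy)-4-{2,6-bis(benzyloxy)-4-[(4-methoxybenzyl)oxy]phenoxy}phenol, via aryl formate 19 (not isolated)
Conditions: mCPBA, CH2Cl2, 0 °C; NaHCO3 wash; K2CO3 (cat.), MeOH, rt, Ar
Reagents that add atoms: mCPBA, O=C(OO)c1cccc(Cl)c1
Why: Baeyer–Villiger oxidation as in step 3; the formyl group that activated the bromide in step 5 becomes the C4 oxygen of ring B.

Step 13
Reactants: 20 2,6-bis(benzyloxy)-4-{2,6-bis(benzyloxy)-4-[(4-methoxybenzyl)oxy]phenoxy}phenol; 7 2,6-bis(benzyloxy)-4-bromobenzaldehyde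
Product: 21 2,6-bis(benzyloxy)-4-(2,6-bis(benzyloxy)-4-{2,6-bis(benzyloxy)-4-[(4-methoxybenzyl)oxy]phenoxy}phenoxy)benzaldehyde
Conditions: CuI (10 mol %), picolinic acid (20 mol %), K3PO4, DMSO, 90 °C, Ar
Reagents that add atoms: none
Why: Ullmann-type C–O coupling as in step 5, a second use of building block 7 with a phenol of the same substitution pattern.

Step 14
Reactants: 21 2,6-bis(benzyloxy)-4-(2,6-bis(benzyloxy)-4-{2,6-bis(benzyloxy)-4-[(4-methoxybenzyl)oxy]phenoxy}phenoxy)benzaldehyde
Product: 22 2-(benzyloxy)-4-(2,6-bis(benzyloxy)-4-{2,6-bis(benzyloxy)-4-[(4-methoxybenzyl)oxy]phenoxy}phenoxy)-6-hydroxybenzaldehyde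
Conditions: MgBr2·OEt2, toluene–Et2O, 60 °C; aq. NH4Cl
Reagents that add atoms: none
Why: chelation-controlled mono-debenzylation as in step 6; only the two benzyl ethers ortho to the formyl group of ring C can chelate, and the first cleavage should shut off the second.

Step 15
Reactants: 22 2-(benzyloxy)-4-(2,6-bis(benzyloxy)-4-{2,6-bis(benzyloxy)-4-[(4-methoxybenzyl)oxy]phenoxy}phenoxy)-6-hydroxybenzaldehyde
Product: 24 3-(benzyloxy)-5-(2,6-bis(benzyloxy)-4-{2,6-bis(benzyloxy)-4-[(4-methoxybenzyl)oxy]phenoxy}phenoxy)benzene-1,2-diol, via catechol monoformate 23 (not isolated)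
Conditions: mCPBA, CH2Cl2, 0 °C; NaHCO3 wash; degassed MeOH, KHCO3 (cat.), 0 °C, Ar
Reagents that add atoms: mCPBA, O=C(OO)c1cccc(Cl)c1
Why: Dakin oxidation as in step 7; it gives the only ring of the A–B–C half that has free hydroxyls.

Step 16
Reactants: 24 3-(benzyloxy)-5-(2,6-bis(benzyloxy)-4-{2,6-bis(benzyloxy)-4-[(4-methoxybenzyl)oxy]phenoxy}phenoxy)benzene-1,2-diol; 18 3,5-bis(benzyloxy)-4-{3,4,5-tris(benzyloxy)-2-[3,4,5-tris(benzyloxy)phenoxy]phenoxy}phenol
Product: 26 3-(benzyloxy)-5-(2,6-bis(benzyloxy)-4-{2,6-bis(benzyloxy)-4-[(4-methoxybenzyl)oxy]phenoxy}phenoxy)-4-(3,5-bis(benzyloxy)-4-{3,4,5-tris(benzyloxy)-2-[3,4,5-tris(benzyloxy)phenoxy]phenoxy}phenoxy)benzene-1,2-diol, via o-quinone 25 (not isolated)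
Conditions: Ag2O, 4 Å molecular sieves, CH2Cl2, −20 °C, filtered under Ar; filtrate added to 18, Cs2CO3 (20 mol %), DMF, −40 to 0 °C; aq. Na2S2O4 work-up
Reagents that add atoms: none
Why: Proposed new method: Ag2O dehydrogenates the C4/C5 catechol of ring C, the only free hydroxyls in 24, to o-quinone 25; the caesium phenoxide of 18 then adds through oxygen to ring carbon C2 (beta to the C4 carbonyl through the C2=C3 bond) or C6 (delta to it), and tautomerisation of the enolate to the aromatic catechol makes the C2(C)–O bond irreversible. The closest known reaction type is the oxa-Michael addition of phenols to catechol-derived o-quinones, which gives aryloxycatechols in copper–amine phenol oxidations and C–O linked digallates from gallate o-quinones; what is new is a quinone with only donor substituents and no unsubstituted beta carbon. No ring is closed and no stereocentre is formed. Chemoselectivity is secured by the substrate, since every other oxygen of both partners is an ether and 18 has a single free hydroxyl. O-attack over C-attack of the ambident phenoxide is favoured by the caesium counter-ion in DMF at low temperature and by the benzyloxy groups that flank the ortho carbons of ring D. Attack at the CH carbons over ipso attack at C1 is favoured because C1 is shielded by the 2,6-bis(benzyloxy)aryl group of ring B, and ipso addition is reversible whereas CH addition is driven on by aromatisation. The choice between C2 and C6 does not matter, because both adducts give the same compound after step 17. In this one operation the two halves of the molecule are joined at the most hindered ether carbon, and ring C reaches its final pentaoxygenated pattern.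

Step 17
Reactants: 26 3-(benzyloxy)-5-(2,6-bis(benzyloxy)-4-{2,6-bis(benzyloxy)-4-[(4-methoxybenzyl)oxy]phenoxy}phenoxy)-4-(3,5-bis(benzyloxy)-4-{3,4,5-tris(benzyloxy)-2-[3,4,5-tris(benzyloxy)phenoxy]phenoxy}phenoxy)benzene-1,2-diol
Product: 27 CNP0114537.0, the free hexadecaphenol
Conditions: H2 (1 atm), Pd(OH)2 on carbon, THF–MeOH, rt; filtered and concentrated under Ar
Reagents that add atoms: none
Why: global hydrogenolysis of thirteen benzyl ethers and the 4-methoxybenzyl ether under neutral conditions; diaryl ethers are inert, and the polyphenol is released without acid, base or oxidant.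

## Compound list

1 | 2,4,6-trihydroxybenzaldehyde | O=Cc1c(O)cc(O)cc1O | starting material
2 | 2,6-dihydroxy-4-[(4-methoxybenzyl)oxy]benzaldehyde | O=Cc1c(O)cc(OCc2ccc(OC)cc2)cc1O | intermediate
3 | 2,6-bis(benzyloxy)-4-[(4-methoxybenzyl)oxy]benzaldehyde | O=Cc1c(OCc2ccccc2)cc(OCc2ccc(OC)cc2)cc1OCc1ccccc1 | intermediate
4 | 2,6-bis(benzyloxy)-4-[(4-methoxybenzyl)oxy]phenyl formate | O=COc1c(OCc2ccccc2)cc(OCc2ccc(OC)cc2)cc1OCc1ccccc1 | intermediate
5 | 2,6-bis(benzyloxy)-4-[(4-methoxybenzyl)oxy]phenol | Oc1c(OCc2ccccc2)cc(OCc2ccc(OC)cc2)cc1OCc1ccccc1 | intermediate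
6 | 4-bromo-2,6-difluorobenzaldehyde | O=Cc1c(F)cc(Br)cc1F | starting material
7 | 2,6-bis(benzyloxy)-4-bromobenzaldehyde | O=Cc1c(OCc2ccccc2)cc(Br)cc1OCc1ccccc1 | intermediate
8 | 2,6-bis(benzyloxy)-4-{2,6-bis(benzyloxy)-4-[(4-methoxybenzyl)oxy]phenoxy}benzaldehyde | O=Cc1c(OCc2ccccc2)cc(Oc2c(OCc3ccccc3)cc(OCc3ccc(OC)cc3)cc2OCc2ccccc2)cc1OCc1ccccc1 | intermediate
9 | 2-(benzyloxy)-4-{2,6-bis(benzyloxy)-4-[(4-methoxybenzyl)oxy]phenoxy}-6-hydroxybenzaldehyde | O=Cc1c(O)cc(Oc2c(OCc3ccccc3)cc(OCc3ccc(OC)cc3)cc2OCc2ccccc2)cc1OCc1ccccc1 | intermediate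
10 | 2-(benzyloxy)-4-{2,6-bis(benzyloxy)-4-[(4-methoxybenzyl)oxy]phenoxy}-6-hydroxyphenyl formate | O=COc1c(O)cc(Oc2c(OCc3ccccc3)cc(OCc3ccc(OC)cc3)cc2OCc2ccccc2)cc1OCc1ccccc1 | intermediate
11 | 3-(benzyloxy)-5-{2,6-bis(benzyloxy)-4-[(4-methoxybenzyl)oxy]phenoxy}benzene-1,2-diol | Oc1c(O)cc(Oc2c(OCc3ccccc3)cc(OCc3ccc(OC)cc3)cc2OCc2ccccc2)cc1OCc1ccccc1 | intermediate
12 | 3,4,5-tris(benzyloxy)benzaldehyde | O=Cc1cc(OCc2ccccc2)c(OCc2ccccc2)c(OCc2ccccc2)c1 | starting material
13 | 3,4,5-tris(benzyloxy)phenyl formate | O=COc1cc(OCc2ccccc2)c(OCc2ccccc2)c(OCc2ccccc2)c1 | intermediate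
14 | 3,4,5-tris(benzyloxy)phenol | Oc1cc(OCc2ccccc2)c(OCc2ccccc2)c(OCc2ccccc2)c1 | intermediate
15 | 3-(benzyloxy)-5-{2,6-bis(benzyloxy)-4-[(4-methoxybenzyl)oxy]phenoxy}cyclohexa-3,5-diene-1,2-dione | O=C1C(=O)C=C(Oc2c(OCc3ccccc3)cc(OCc3ccc(OC)cc3)cc2OCc2ccccc2)C=C1OCc1ccccc1 | intermediate
16 | 3-(benzyloxy)-5-{2,6-bis(benzyloxy)-4-[(4-methoxybenzyl)oxy]phenoxy}-4-[3,4,5-tris(benzyloxy)phenoxy]benzene-1,2-diol | Oc1cc(Oc2c(OCc3ccccc3)cc(OCc3ccc(OC)cc3)cc2OCc2ccccc2)c(Oc2cc(OCc3ccccc3)c(OCc3ccccc3)c(OCc3ccccc3)c2)c(OCc2ccccc2)c1O | intermediate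
17 | 1,2,3-tris(benzyloxy)-5-{2,6-bis(benzyloxy)-4-[(4-methoxybenzyl)oxy]phenoxy}-4-[3,4,5-tris(benzyloxy)phenoxy]benzene | O(Cc1ccccc1)c1cc(Oc2c(OCc3ccccc3)cc(OCc3ccc(OC)cc3)cc2OCc2ccccc2)c(Oc2cc(OCc3ccccc3)c(OCc3ccccc3)c(OCc3ccccc3)c2)c(OCc2ccccc2)c1OCc1ccccc1 | intermediate
18 | 3,5-bis(benzyloxy)-4-{3,4,5-tris(benzyloxy)-2-[3,4,5-tris(benzyloxy)phenoxy]phenoxy}phenol | O(Cc1ccccc1)c1cc(Oc2c(OCc3ccccc3)cc(O)cc2OCc2ccccc2)c(Oc2cc(OCc3ccccc3)c(OCc3ccccc3)c(OCc3ccccc3)c2)c(OCc2ccccc2)c1OCc1ccccc1 | intermediate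
19 | 2,6-bis(benzyloxy)-4-{2,6-bis(benzyloxy)-4-[(4-methoxybenzyl)oxy]phenoxy}phenyl formate | O=COc1c(OCc2ccccc2)cc(Oc2c(OCc3ccccc3)cc(OCc3ccc(OC)cc3)cc2OCc2ccccc2)cc1OCc1ccccc1 | intermediate
20 | 2,6-bis(benzyloxy)-4-{2,6-bis(benzyloxy)-4-[(4-methoxybenzyl)oxy]phenoxy}phenol | Oc1c(OCc2ccccc2)cc(Oc2c(OCc3ccccc3)cc(OCc3ccc(OC)cc3)cc2OCc2ccccc2)cc1OCc1ccccc1 | intermediate
21 | 2,6-bis(benzyloxy)-4-(2,6-bis(benzyloxy)-4-{2,6-bis(benzyloxy)-4-[(4-methoxybenzyl)oxy]phenoxy}phenoxy)benzaldehyde | O=Cc1c(OCc2ccccc2)cc(Oc2c(OCc3ccccc3)cc(Oc3c(OCc4ccccc4)cc(OCc4ccc(OC)cc4)cc3OCc3ccccc3)cc2OCc2ccccc2)cc1OCc1ccccc1 | intermediate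
22 | 2-(benzyloxy)-4-(2,6-bis(benzyloxy)-4-{2,6-bis(benzyloxy)-4-[(4-methoxybenzyl)oxy]phenoxy}phenoxy)-6-hydroxybenzaldehyde | O=Cc1c(O)cc(Oc2c(OCc3ccccc3)cc(Oc3c(OCc4ccccc4)cc(OCc4ccc(OC)cc4)cc3OCc3ccccc3)cc2OCc2ccccc2)cc1OCc1ccccc1 | intermediate
23 | 2-(benzyloxy)-4-(2,6-bis(benzyloxy)-4-{2,6-bis(benzyloxy)-4-[(4-methoxybenzyl)oxy]phenoxy}phenoxy)-6-hydroxyphenyl formate | O=COc1c(O)cc(Oc2c(OCc3ccccc3)cc(Oc3c(OCc4ccccc4)cc(OCc4ccc(OC)cc4)cc3OCc3ccccc3)cc2OCc2ccccc2)cc1OCc1ccccc1 | intermediate
24 | 3-(benzyloxy)-5-(2,6-bis(benzyloxy)-4-{2,6-bis(benzyloxy)-4-[(4-methoxybenzyl)oxy]phenoxy}phenoxy)benzene-1,2-diol | Oc1c(O)cc(Oc2c(OCc3ccccc3)cc(Oc3c(OCc4ccccc4)cc(OCc4ccc(OC)cc4)cc3OCc3ccccc3)cc2OCc2ccccc2)cc1OCc1ccccc1 | intermediate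
25 | 3-(benzyloxy)-5-(2,6-bis(benzyloxy)-4-{2,6-bis(benzyloxy)-4-[(4-methoxybenzyl)oxy]phenoxy}phenoxy)cyclohexa-3,5-diene-1,2-dione | O=C1C(=O)C=C(Oc2c(OCc3ccccc3)cc(Oc3c(OCc4ccccc4)cc(OCc4ccc(OC)cc4)cc3OCc3ccccc3)cc2OCc2ccccc2)C=C1OCc1ccccc1 | intermediate
26 | 3-(benzyloxy)-5-(2,6-bis(benzyloxy)-4-{2,6-bis(benzyloxy)-4-[(4-methoxybenzyl)oxy]phenoxy}phenoxy)-4-(3,5-bis(benzyloxy)-4-{3,4,5-tris(benzyloxy)-2-[3,4,5-tris(benzyloxy)phenoxy]phenoxy}phenoxy)benzene-1,2-diol | Oc1cc(Oc2c(OCc3ccccc3)cc(Oc3c(OCc4ccccc4)cc(OCc4ccc(OC)cc4)cc3OCc3ccccc3)cc2OCc2ccccc2)c(Oc2cc(OCc3ccccc3)c(Oc3cc(OCc4ccccc4)c(OCc4ccccc4)c(OCc4ccccc4)c3Oc3cc(OCc4ccccc4)c(OCc4ccccc4)c(OCc4ccccc4)c3)c(OCc3ccccc3)c2)c(OCc2ccccc2)c1O | intermediate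
27 | CNP0114537.0, 2-[4-(2-{4-[2-(3,4,5-trihydroxyphenoxy)-3,4,5-trihydroxyphenoxy]-3,5-dihydroxyphenoxy}-3,4,5-trihydroxyphenoxy)-3,5-dihydroxyphenoxy]benzene-1,3,5-triol | Oc1cc(O)c(Oc2cc(O)c(Oc3cc(O)c(O)c(O)c3Oc3cc(O)c(Oc4cc(O)c(O)c(O)c4Oc4cc(O)c(O)c(O)c4)c(O)c3)c(O)c2)c(O)c1 | target

## Step count and least certain steps

Total step count: 17. Longest linear sequence: 11 steps (steps 1, 2, 3, 5, 6, 7, 9, 10, 11, 16, 17).

**Step 16 (key step, labelled).** Four things can go wrong.
- The phenoxide may attack the aryloxy-bearing carbon C1 of the quinone, which is a vinylogous ester carbon. Loss of the ring B phenoxide would then exchange the aryloxy groups and scramble the fragments.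
- The ambident phenoxide may attack through its ortho carbon and give a biaryl.
- The adduct, being more electron-rich than the starting catechol, may be oxidised by unreacted quinone. This redox exchange would stall conversion near one half until the reductive work-up; the recovered catechol could be recycled.
- The quinone may dimerise before it is trapped.

Fallback from known reactions: it sets out from phenol 20 and comes back to the route at 27. Bromination of 7 with NBS should give 2,6-bis(benzyloxy)-3,4-dibromobenzaldehyde F1. Ullmann coupling of 20 with F1 should occur at the bromide para to the formyl group and give the trimer bromo aldehyde F2. A second, forcing Ullmann coupling (CuI, N,N-dimethylglycine, Cs2CO3, dioxane, 110 °C) of the remaining hindered bromide of F2 with phenol 18 should give the hexamer aldehyde F3. Baeyer–Villiger oxidation and methanolysis should give the hexamer phenol F4, and hydrogenolysis under the conditions of step 17 would give 27.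

**Step 9 (labelled).** The same processes as in step 16 can occur: aryloxy exchange by ipso attack, C-attack, redox exchange with unreacted quinone and quinone dimerisation. They are less costly here because 14 can be used in excess. The fallback sets out from phenol 5 and comes back at 17. Ullmann coupling of 5 with 2,6-bis(benzyloxy)-3,4-dibromobenzaldehyde F1 at the para bromide should give the dimer bromo aldehyde F5. Forcing Ullmann coupling of F5 with 14 should give the trimer aldehyde F6. Baeyer–Villiger oxidation and methanolysis should give the trimer phenol F7, and benzylation with BnBr and K2CO3 would give 17.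

**Step 14 (and step 6, the same reaction).** The debenzylation may lose selectivity: the second ortho benzyl ether may be cleaved on prolonged heating, or the Lewis acid may cleave the 4-methoxybenzyl ether. The fallback differentiates the two ortho oxygens in the building block instead; it sets out from phenol 20 and comes back at 22. Sequential SNAr on 6, first with one equivalent of benzyl alcohol to 2-(benzyloxy)-4-bromo-6-fluorobenzaldehyde F8 and then with allyl alcohol, should give 2-(allyloxy)-6-(benzyloxy)-4-bromobenzaldehyde F9. Ullmann coupling of F9 with 20 should give the trimer allyl ether aldehyde F10, and deallylation with Pd(PPh3)4 and morpholine would give 22.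

**Step 13 (and step 5).** The electron-rich, doubly ortho-substituted phenoxide may be oxidised under copper catalysis, with loss of its para aryloxy group and formation of a quinone, or the coupling may be sluggish. The metal-free fallback sets out from 20 and comes back at 21. SNAr of the phenoxide of 20 on commercial 2,4,6-trifluorobenzaldehyde should occur at the fluoride para to the formyl group, since the bulky nucleophile avoids the ortho positions, and give the 4-aryloxy-2,6-difluorobenzaldehyde F11. Double SNAr with benzyl alcohol and Cs2CO3, as in step 4, would then give 21.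

**Step 1.** The alkylation may run on to a second hydroxyl, or the activated ring may be C-alkylated by the benzylic chloride. The fallback sets out from 7 and comes back at 3: copper-catalysed etherification of the aryl bromide of 7 with 4-methoxybenzyl alcohol (CuI, 3,4,7,8-tetramethyl-1,10-phenanthroline, Cs2CO3, toluene, 110 °C) would give 3 directly, without a new intermediate.

**Step 17.** Debenzylation may stop short as the intermediates become polar and bind to the catalyst, and the free polyphenol may be oxidised by air during isolation. The fallback sets out from 26 and comes back at 27. Hydrogenolysis followed directly by acetylation of the filtrate with Ac2O and pyridine should give the stable hexadecaacetate F12, which can be purified by chromatography. Acid methanolysis (HCl in MeOH, Ar) would then release 27.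

## Further compounds

F1 | step 16 | 2,6-bis(benzyloxy)-3,4-dibromobenzaldehyde | O=Cc1c(OCc2ccccc2)cc(Br)c(Br)c1OCc1ccccc1
F2 | step 16 | 2,6-bis(benzyloxy)-4-(2,6-bis(benzyloxy)-4-{2,6-bis(benzyloxy)-4-[(4-methoxybenzyl)oxy]phenoxy}phenoxy)-3-bromobenzaldehyde | O=Cc1c(OCc2ccccc2)cc(Oc2c(OCc3ccccc3)cc(Oc3c(OCc4ccccc4)cc(OCc4ccc(OC)cc4)cc3OCc3ccccc3)cc2OCc2ccccc2)c(Br)c1OCc1ccccc1
F3 | step 16 | 2,6-bis(benzyloxy)-4-(2,6-bis(benzyloxy)-4-{2,6-bis(benzyloxy)-4-[(4-methoxybenzyl)oxy]phenoxy}phenoxy)-3-(3,5-bis(benzyloxy)-4-{3,4,5-tris(benzyloxy)-2-[3,4,5-tris(benzyloxy)phenoxy]phenoxy}phenoxy)benzaldehyde | O=Cc1c(OCc2ccccc2)cc(Oc2c(OCc3ccccc3)cc(Oc3c(OCc4ccccc4)cc(OCc4ccc(OC)cc4)cc3OCc3ccccc3)cc2OCc2ccccc2)c(Oc2cc(OCc3ccccc3)c(Oc3cc(OCc4ccccc4)c(OCc4ccccc4)c(OCc4ccccc4)c3Oc3cc(OCc4ccccc4)c(OCc4ccccc4)c(OCc4ccccc4)c3)c(OCc3ccccc3)c2)c1OCc1ccccc1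
F4 | step 16 | 2,6-bis(benzyloxy)-4-(2,6-bis(benzyloxy)-4-{2,6-bis(benzyloxy)-4-[(4-methoxybenzyl)oxy]phenoxy}phenoxy)-3-(3,5-bis(benzyloxy)-4-{3,4,5-tris(benzyloxy)-2-[3,4,5-tris(benzyloxy)phenoxy]phenoxy}phenoxy)phenol | Oc1c(OCc2ccccc2)cc(Oc2c(OCc3ccccc3)cc(Oc3c(OCc4ccccc4)cc(OCc4ccc(OC)cc4)cc3OCc3ccccc3)cc2OCc2ccccc2)c(Oc2cc(OCc3ccccc3)c(Oc3cc(OCc4ccccc4)c(OCc4ccccc4)c(OCc4ccccc4)c3Oc3cc(OCc4ccccc4)c(OCc4ccccc4)c(OCc4ccccc4)c3)c(OCc3ccccc3)c2)c1OCc1ccccc1
F5 | step 9 | 2,6-bis(benzyloxy)-4-{2,6-bis(benzyloxy)-4-[(4-methoxybenzyl)oxy]phenoxy}-3-bromobenzaldehyde | O=Cc1c(OCc2ccccc2)cc(Oc2c(OCc3ccccc3)cc(OCc3ccc(OC)cc3)cc2OCc2ccccc2)c(Br)c1OCc1ccccc1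
F6 | step 9 | 2,6-bis(benzyloxy)-4-{2,6-bis(benzyloxy)-4-[(4-methoxybenzyl)oxy]phenoxy}-3-[3,4,5-tris(benzyloxy)phenoxy]benzaldehyde | O=Cc1c(OCc2ccccc2)cc(Oc2c(OCc3ccccc3)cc(OCc3ccc(OC)cc3)cc2OCc2ccccc2)c(Oc2cc(OCc3ccccc3)c(OCc3ccccc3)c(OCc3ccccc3)c2)c1OCc1ccccc1
F7 | step 9 | 2,6-bis(benzyloxy)-4-{2,6-bis(benzyloxy)-4-[(4-methoxybenzyl)oxy]phenoxy}-3-[3,4,5-tris(benzyloxy)phenoxy]phenol | Oc1c(OCc2ccccc2)cc(Oc2c(OCc3ccccc3)cc(OCc3ccc(OC)cc3)cc2OCc2ccccc2)c(Oc2cc(OCc3ccccc3)c(OCc3ccccc3)c(OCc3ccccc3)c2)c1OCc1ccccc1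
F8 | step 14 | 2-(benzyloxy)-4-bromo-6-fluorobenzaldehyde | O=Cc1c(F)cc(Br)cc1OCc1ccccc1
F9 | step 14 | 2-(allyloxy)-6-(benzyloxy)-4-bromobenzaldehyde | O=Cc1c(OCC=C)cc(Br)cc1OCc1ccccc1
F10 | step 14 | 2-(allyloxy)-6-(benzyloxy)-4-(2,6-bis(benzyloxy)-4-{2,6-bis(benzyloxy)-4-[(4-methoxybenzyl)oxy]phenoxy}phenoxy)benzaldehyde | O=Cc1c(OCC=C)cc(Oc2c(OCc3ccccc3)cc(Oc3c(OCc4ccccc4)cc(OCc4ccc(OC)cc4)cc3OCc3ccccc3)cc2OCc2ccccc2)cc1OCc1ccccc1
F11 | step 13 | 4-(2,6-bis(benzyloxy)-4-{2,6-bis(benzyloxy)-4-[(4-methoxybenzyl)oxy]phenoxy}phenoxy)-2,6-difluorobenzaldehyde | O=Cc1c(F)cc(Oc2c(OCc3ccccc3)cc(Oc3c(OCc4ccccc4)cc(OCc4ccc(OC)cc4)cc3OCc3ccccc3)cc2OCc2ccccc2)cc1F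
F12 | step 17 | hexadecaacetate of 27 | CC(=O)Oc1cc(OC(C)=O)c(Oc2cc(OC(C)=O)c(Oc3cc(OC(C)=O)c(OC(C)=O)c(OC(C)=O)c3Oc3cc(OC(C)=O)c(Oc4cc(OC(C)=O)c(OC(C)=O)c(OC(C)=O)c4Oc4cc(OC(C)=O)c(OC(C)=O)c(OC(C)=O)c4)c(OC(C)=O)c3)c(OC(C)=O)c2)c(OC(C)=O)c1
F0 | step 1 | none | none
A1 | alternative 1 | hexadecamethyl ether of 27 | COc1cc(OC)c(Oc2cc(OC)c(Oc3cc(OC)c(OC)c(OC)c3Oc3cc(OC)c(Oc4cc(OC)c(OC)c(OC)c4Oc4cc(OC)c(OC)c(OC)c4)c(OC)c3)c(OC)c2)c(OC)c1
A2 | alternative 2 | 3-(benzyloxy)-4,5-dibromocyclohexa-3,5-diene-1,2-dione | O=C1C(=O)C=C(Br)C(Br)=C1OCc1ccccc1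
A3 | alternative 3 | methyl 3,5-dioxo-6-{3,4,5-tris(benzyloxy)-2-[3,4,5-tris(benzyloxy)phenoxy]phenoxy}hexanoate | COC(=O)CC(=O)CC(=O)COc1cc(OCc2ccccc2)c(OCc2ccccc2)c(OCc2ccccc2)c1Oc1cc(OCc2ccccc2)c(OCc2ccccc2)c(OCc2ccccc2)c1
A4 | alternative 3 | 2-{3,4,5-tris(benzyloxy)-2-[3,4,5-tris(benzyloxy)phenoxy]phenoxy}benzene-1,3,5-triol | Oc1cc(O)c(Oc2cc(OCc3ccccc3)c(OCc3ccccc3)c(OCc3ccccc3)c2Oc2cc(OCc3ccccc3)c(OCc3ccccc3)c(OCc3ccccc3)c2)c(O)c1
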